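The leftover on paper in ochre, red, violet and blue is substrate: with at least one coupling partner entering per substrate on the way to product, 0.0500 M of substrate finds no partner.

| setting | alder | maple | ash | ochre | red | violet | blue |
|---|---|---|---|---|---|---|---|
| substrate | 0.50 M | 0.50 M | 0.50 M | 0.50 M | 0.50 M | 0.50 M | 0.50 M |
| coupling partner | 0.23 M | 0.34 M | 0.45 M | 0.450 M | 0.450 M | 0.450 M | 0.450 M |
| capture agent | 10 mM | 10 mM | 5 mM | 10.0 mM | 10.0 mM | 10.0 mM | 10.0 mM |
| temperature | 35 °C | 68 °C | 35 °C | 60 °C | 80 °C | 20 °C | 40 °C |
| remark | run made earlier | run made earlier | run made earlier |  |  |  |  |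
| time |  |  |  | 5.0 d | 5.0 d | 5.0 d | 5.0 d |

| run | time / d | product / % |
|---|---|---|
| alder | 0.833 | 0 |
| alder | 1.25 | 0 |
| alder | 2.00 | 0 |
| alder | 4.00 | 0.3 |
| alder | 6.00 | 0.4 |
| alder | 10.0 | 0 |
| maple | 0.500 | 0.5 |
| maple | 1.04 | 3.4 |
| maple | 1.67 | 7.2 |
| maple | 2.08 | 10.7 |
| maple | 2.50 | 13.6 |
| maple | 3.00 | 17.5 |
| ash | 0.833 | 0 |
| ash | 3.00 | 0.3 |
| ash | 4.00 | 0 |
| ash | 6.00 | 0 |
| ash | 10.0 | 0 |

(scatter of a reading: 0.3 percentage points)

- the flask with the highest amount of product, in percent of the substrate charged ("all alike" if they lie within 1.5 percentage points) (ochre / red / violet / blue / all alike)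
- final product, as a percentage of the substrate charged, in ochre
- final product, as a percentage of the substrate charged, in red
- final product, as a percentage of the substrate charged, in violet
- final product, as a percentage of the substrate charged, in blue

- steps thought possible: substrate + coupling partner -> intermediate A; intermediate A <-> intermediate B; coupling partner + intermediate A <-> intermediate C; intermediate A -> intermediate D; intermediate D -> product; intermediate C <-> intermediate E; intermediate E + capture agent -> trapped intermediate

The bench habit is to freeze the coupling partner at its charge, the pseudo-first-order view, under which substrate decays towards nothing and product heads for the whole charge. Freezing wants partner far above substrate. Here the partner charge over the substrate charge is 90.0%, and this ratio is the ceiling: the product, in percent of the substrate charged, that the coupling partner as limiting reagent can pay for. The border already shows in maple, whose last reading of 17.5% has by itself claimed 25.7% of its partner charge, so a frozen partner is a rough picture from there on.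

Product goes with heat in the runs so far, though the charges differ too: ash at 35 °C with 0.45 M of coupling partner reads 0.3% at 3.00 d, and maple at 68 °C with less partner reads 17.5% at 3.00 d. This reckoning therefore puts red, the hottest flask, first and under the ceiling, and it gives no height for red. The forecast names red, with 13% in ochre, 58% in red, 0% in violet and 0.2% in blue, red “slowing through second-order depletion”.

The flasks give 13.3% in ochre, 68.4% in red, 0% in violet and 0.0527% in blue, so red leads, and red ends 10 percentage points above the forecast. Red holds 76.0% of its ceiling at 5.00 d. Left until 50.0 d, red reads 89.7% against the ceiling of 90.0%, with 0.225% of its coupling partner and 10.2% of its substrate remaining, the leftover being 10.0% of the charge. The neighbour of violet with 0.30 M of substrate turns the reckoning round: its coupling partner charge stands 0.150 M above its substrate charge, so substrate is the limiting reagent there and its ceiling is 100%. That neighbour reads 0% of product at 5.00 d, with 99.4% of its substrate still there.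

    substrate + coupling partner → intermediate A (k = 0.0641 /M/h, Ea = 90.0 kJ/mol)
    intermediate A ⇌ intermediate B (K = 1.12, k = 0.00732 /h, Ea = 125 kJ/mol, ΔH = −13.0 kJ/mol)
    coupling partner + intermediate A ⇌ intermediate C (K = 1.20 /M, k = 0.0497 /M/h, Ea = 76.0 kJ/mol, ΔH = −73.0 kJ/mol)
    intermediate A → intermediate D (k = 0.125 /h, Ea = 111 kJ/mol)
    intermediate D → product (k = 0.511 /h, Ea = 112 kJ/mol)
    intermediate C ⇌ intermediate E (K = 0.540, k = 0.0318 /h, Ea = 116 kJ/mol, ΔH = −31.0 kJ/mol)
    intermediate E + capture agent → trapped intermediate (k = 0.0139 /M/h, Ea = 90.0 kJ/mol)
    (constants at 80 °C)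

The numbers in the tables were generated by integration on assumed constants.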